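**Plan**

- Target 17 is achiral. Ring A carries C1 OH, C2 O‑aryl (ring B = 2,4‑dibromophenyl), C3 Br, C4 OMe, C5 Br and C6 H, so no stereocentre has to be set.
- Retrosynthesis: the C3–Br and C5–Br bonds are cut first (bromination ortho to the C4 methoxy group on the O1 acetate). Ring A is then cut at C3–C4, C1–C2 and C1–C6.
- The enabling feature is that ring A is a 4‑methoxyphenol (C1 OH para to C4 OMe) with its aryloxy group at C2 next to the hydroxyl. A methoxy(vinyl)carbene chromium complex (C4, C5, C6), a terminal aryloxyalkyne (C2, C3) and one CO ligand (C1) give exactly this pattern on benzannulation.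
- Forward: ring B is bought with both bromines as 2,4‑dibromophenol and converted into the aryl ethynyl ether 7 (steps 1–4, no organolithium or amide base). The carbene complex 12 comes from Cr(CO)6 in one step (step 5).
- Ring A, the only ring built, is closed in step 6. Acetylation, double bromination at C5 and C3, and deacetylation (steps 7–9) finish the synthesis.

Key step: step 6

Remark: 7 and 12 are both prone to polymerisation, so each is assumed to be made shortly before step 6 and kept cold under argon. Compound 6 is drawn as the Z isomer expected to predominate; any E isomer is carried along.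

**Route**

Step 1
Reactants: 1 2,4‑dibromophenol; 2 1,2‑dibromoethane
Product: 3 2,4‑dibromo‑1‑(2‑bromoethoxy)benzene
Conditions: K2CO3, 2 (5 equiv), MeCN, reflux
Reagents that add atoms: none
Why: Williamson ether synthesis of a phenoxide with a primary bromide, the excess of dihalide suppressing double aryloxylation.

Step 2
Reactants: 3 2,4‑dibromo‑1‑(2‑bromoethoxy)benzene
Product: 4 2,4‑dibromo‑1‑(ethenyloxy)benzene
Conditions: KOt‑Bu, THF, 0 °C → rt
Reagents that add atoms: none
Why: E2 dehydrobromination of a 2‑aryloxyethyl bromide by a hindered alkoxide, the standard entry to aryl vinyl ethers, run in THF at or below room temperature so that the aryl bromides are not touched.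

Step 3
Reactants: 4 2,4‑dibromo‑1‑(ethenyloxy)benzene
Product: 6 (Z)‑2,4‑dibromo‑1‑[(2‑bromoethenyl)oxy]benzene, via dibromoethyl ether 5 (not isolated)
Conditions: Br2 (1.05 equiv), CH2Cl2, −78 °C; then i‑Pr2NEt, −78 → 40 °C
Reagents that add atoms: bromine, BrBr
Why: Electrophilic addition of bromine to the enol ether double bond (far faster than substitution on the twice‑brominated ring B) followed by amine‑induced loss of HBr from the α‑bromo ether, the classical bromination–dehydrobromination route to 2‑bromovinyl ethers.

Step 4
Reactants: 6 (Z)‑2,4‑dibromo‑1‑[(2‑bromoethenyl)oxy]benzene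
Product: 7 2,4‑dibromo‑1‑(ethynyloxy)benzene
Conditions: KOt‑Bu (1.3 equiv), THF, −78 → 0 °C; cold pentane/aq. NH4Cl work‑up, solution used at once
Reagents that add atoms: none
Why: Anti‑periplanar E2 dehydrobromination of the (Z)‑2‑bromovinyl ether, the usual last step of aryloxyacetylene synthesis, done cold with an alkoxide in place of organolithium or amide bases so that the aryl bromides are neither exchanged nor turned into arynes.

Step 5
Reactants: 8 vinyl bromide; 9 chromium hexacarbonyl Cr(CO)6
Product: 12 pentacarbonyl[methoxy(vinyl)carbene]chromium (CO)5Cr=C(OMe)CH=CH2, via vinyllithium 10 (not isolated), via lithium acryloylchromate 11 (not isolated)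
Conditions: t‑BuLi (2 equiv), Et2O, −78 °C; then Cr(CO)6, −78 °C → rt; then Me3OBF4, CH2Cl2, 0 °C; rapid cold filtration through silica under argon
Reagents that add atoms: trimethyloxonium tetrafluoroborate, C[O+](C)C.F[B-](F)(F)F
Why: Fischer carbene complex synthesis, in which vinyllithium from bromine–lithium exchange adds to a CO ligand of Cr(CO)6 and the resulting acylchromate is O‑methylated by the oxonium salt.

Step 6
Reactants: 12 pentacarbonyl[methoxy(vinyl)carbene]chromium; 7 2,4‑dibromo‑1‑(ethynyloxy)benzene
Product: 14 2‑(2,4‑dibromophenoxy)‑4‑methoxyphenol, via arene tricarbonylchromium complex 13 (not isolated)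
Conditions: 7 (1.5 equiv), degassed THF, 50 °C, argon; then air, light, Et2O/MeCN, rt
Reagents that add atoms: none
Why: Thermal loss of one CO from 12 lets the terminal alkyne of 7 coordinate and insert into the Cr=C bond, so that its CH carbon bonds to the former carbene carbon (C3–C4) and the OAr‑bearing carbon becomes the new carbene carbon; migration of a CO ligand onto that carbon gives a chromium‑bound dienylketene (C1–C2), whose ring closure onto the vinyl terminus (C1–C6) and keto–enol tautomerisation deliver the arene complex 13, from which air releases 14. This is the Dötz benzannulation of an alkenyl(alkoxy)carbene chromium complex with a terminal heteroatom‑substituted alkyne, a reaction type known for aryl alkynyl ethers. Ring A, the only ring formed, closes by a thermally allowed disrotatory 6π‑electrocyclisation of the metal‑templated dienylketene. No stereocentre is created. The one selectivity needed is the sense of alkyne insertion, and both the size difference between H and OAr and the polarisation of the alkynyl ether (nucleophilic CH carbon toward the electrophilic carbene carbon) put OAr next to the CO‑derived C1, so the carbene methoxy group ends up para to the new hydroxyl and the two hydroquinone oxygens are differentiated from the outset. The aryl bromides of ring B are inert to zerovalent chromium carbonyls at 50 °C and should pass through unchanged.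

Step 7
Reactants: 14 2‑(2,4‑dibromophenoxy)‑4‑methoxyphenol
Product: 15 2‑(2,4‑dibromophenoxy)‑4‑methoxyphenyl acetate
Conditions: Ac2O, pyridine, DMAP (cat.), rt
Reagents that add atoms: acetic anhydride, CC(=O)OC(C)=O
Why: Nucleophile‑catalysed O‑acylation of a phenol, which turns the strongest donor on ring A (the C1 hydroxyl, directing to C6) into a weak one before bromination.

Step 8
Reactants: 15 2‑(2,4‑dibromophenoxy)‑4‑methoxyphenyl acetate
Product: 16 3,5‑dibromo‑2‑(2,4‑dibromophenoxy)‑4‑methoxyphenyl acetate
Conditions: Br2 (2.3 equiv), NaOAc, AcOH, rt → 45 °C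
Reagents that add atoms: bromine, BrBr
Why: Electrophilic aromatic bromination in which, with O1 acylated, the C4 methoxy and C2 aryloxy groups are the only strong donors on ring A and jointly direct first to C5 (ortho to OMe, para to OAr) and then to C3 (ortho to both), whereas C6 has only the weakly donating acetoxy group ortho and ring B is deactivated by its two bromines.

Step 9
Reactants: 16 3,5‑dibromo‑2‑(2,4‑dibromophenoxy)‑4‑methoxyphenyl acetate
Product: 17 3,5‑dibromo‑2‑(2,4‑dibromophenoxy)‑4‑methoxyphenol (target)
Conditions: methanolic HCl (cat.), MeOH, 40 °C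
Reagents that add atoms: none
Why: Acid‑catalysed transesterification (methanolysis) of the aryl acetate, conditions under which the methyl ether, the diaryl ether and the four aryl bromides are stable.

**Compound list**

1 | 2,4‑dibromophenol | Oc1ccc(Br)cc1Br | starting material
2 | 1,2‑dibromoethane | BrCCBr | starting material
3 | 2,4‑dibromo‑1‑(2‑bromoethoxy)benzene | BrCCOc1ccc(Br)cc1Br | intermediate
4 | 2,4‑dibromo‑1‑(ethenyloxy)benzene | C=COc1ccc(Br)cc1Br | intermediate
5 | 2,4‑dibromo‑1‑(1,2‑dibromoethoxy)benzene, racemic | BrCC(Br)Oc1ccc(Br)cc1Br | intermediate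
6 | (Z)‑2,4‑dibromo‑1‑[(2‑bromoethenyl)oxy]benzene | Br/C=C\Oc1ccc(Br)cc1Br | intermediate
7 | 2,4‑dibromo‑1‑(ethynyloxy)benzene | C#COc1ccc(Br)cc1Br | intermediate
8 | vinyl bromide | C=CBr | starting material
9 | chromium hexacarbonyl Cr(CO)6 | O=C=[Cr](=C=O)(=C=O)(=C=O)(=C=O)=C=O | starting material
10 | vinyllithium | [Li]C=C | intermediate
11 | lithium pentacarbonyl(1‑oxidoprop‑2‑en‑1‑ylidene)chromate (lithium acryloylchromate) | [Li+].[O-]C(C=C)=[Cr](=C=O)(=C=O)(=C=O)(=C=O)=C=O | intermediate
12 | pentacarbonyl[methoxy(vinyl)carbene]chromium, (CO)5Cr=C(OMe)CH=CH2 | COC(C=C)=[Cr](=C=O)(=C=O)(=C=O)(=C=O)=C=O | intermediate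
13 | tricarbonyl[η6‑2‑(2,4‑dibromophenoxy)‑4‑methoxyphenol]chromium, Cr(CO)3 bound to ring A (the η6 bond is not expressed in the SMILES) | COc1ccc(O)c(Oc2ccc(Br)cc2Br)c1.O=C=[Cr](=C=O)=C=O | intermediate
14 | 2‑(2,4‑dibromophenoxy)‑4‑methoxyphenol | COc1ccc(O)c(Oc2ccc(Br)cc2Br)c1 | intermediate
15 | 2‑(2,4‑dibromophenoxy)‑4‑methoxyphenyl acetate | COc1ccc(OC(C)=O)c(Oc2ccc(Br)cc2Br)c1 | intermediate
16 | 3,5‑dibromo‑2‑(2,4‑dibromophenoxy)‑4‑methoxyphenyl acetate | COc1c(Br)cc(OC(C)=O)c(Oc2ccc(Br)cc2Br)c1Br | intermediate
17 | 3,5‑dibromo‑2‑(2,4‑dibromophenoxy)‑4‑methoxyphenol | COc1c(Br)cc(O)c(Oc2ccc(Br)cc2Br)c1Br | target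

**Step count and risks**

Total steps: 9. Longest linear sequence: 8 (steps 1, 2, 3, 4, 6, 7, 8, 9 from 2,4‑dibromophenol); step 5 is a one‑step side branch that joins at step 6.

Steps most likely to fail:

1. Step 6. After alkyne insertion the new carbene carbon is stabilised by its aryloxy group and may take up CO only slowly. Oligomerisation of the labile alkynyl ether, or diversion of the vinylcarbene into products that have not incorporated CO, could then outrun ring closure. Fallback, setting out from 1 and returning at 14: nucleophilic aromatic substitution of 2‑fluoro‑4‑methoxybenzaldehyde by the phenoxide of 1 (K2CO3, DMF, 120 °C) should give 2‑(2,4‑dibromophenoxy)‑4‑methoxybenzaldehyde F1. Baeyer–Villiger oxidation with mCPBA in CH2Cl2, in which the electron‑rich aryl group migrates, should give 2‑(2,4‑dibromophenoxy)‑4‑methoxyphenyl formate F2. Methanolysis with catalytic methanolic HCl then gives 14, and steps 7–9 follow unchanged.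

2. Step 8. The second bromination has to enter the crowded C3 position between two ether oxygens. It may stall, and forcing it may bring over‑bromination at C6 or at C6' of ring B. Fallback, setting out from 15 and returning at 16: BBr3 (CH2Cl2, −78 → 0 °C) should cleave the methyl ether while sparing the aryl acetate, giving 2‑(2,4‑dibromophenoxy)‑4‑hydroxyphenyl acetate F3. The free C4 hydroxyl then directs Br2 (2 equiv, NaOAc, AcOH, 0 °C → rt) to both of its ortho positions, C3 and C5, giving 3,5‑dibromo‑2‑(2,4‑dibromophenoxy)‑4‑hydroxyphenyl acetate F4. O‑Methylation of this acidic dibromophenol with Me3SiCHN2 in toluene/MeOH, which needs no base and so avoids acetyl scrambling, gives 16.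

3. Step 5. The unsubstituted vinyl group of 12 is a strong acceptor, and the complex may polymerise during O‑methylation, filtration or storage, so that too little survives for step 6. Fallback, setting out from 9 (and using 7 as in the main route) and returning at 14: (E)‑(2‑bromovinyl)trimethylsilane and t‑BuLi (Et2O, −78 °C) give (E)‑2‑(trimethylsilyl)vinyllithium F5, which adds to Cr(CO)6 to give the lithium acylchromate F6. Me3OBF4 converts this into pentacarbonyl{methoxy[(E)‑2‑(trimethylsilyl)vinyl]carbene}chromium F7, a silyl‑capped stand‑in for 12 that should resist polymerisation. Benzannulation of F7 with 7 (THF, 50 °C) forms the same three bonds; in the cyclohexadienone intermediate the silyl group on C6 shifts to O1 in place of the proton. This should give the Cr(CO)3 complex of the aryl silyl ether F8 and, after exposure to air, [2‑(2,4‑dibromophenoxy)‑4‑methoxyphenoxy]trimethylsilane F9. Dilute HCl in THF/water removes the silyl group and gives 14.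

**Further compounds**

F1 | step 6 | 2‑(2,4‑dibromophenoxy)‑4‑methoxybenzaldehyde | COc1ccc(C=O)c(Oc2ccc(Br)cc2Br)c1
F2 | step 6 | 2‑(2,4‑dibromophenoxy)‑4‑methoxyphenyl formate | COc1ccc(OC=O)c(Oc2ccc(Br)cc2Br)c1
F3 | step 8 | 2‑(2,4‑dibromophenoxy)‑4‑hydroxyphenyl acetate | CC(=O)Oc1ccc(O)cc1Oc1ccc(Br)cc1Br
F4 | step 8 | 3,5‑dibromo‑2‑(2,4‑dibromophenoxy)‑4‑hydroxyphenyl acetate | CC(=O)Oc1cc(Br)c(O)c(Br)c1Oc1ccc(Br)cc1Br
F5 | step 5 | (E)‑2‑(trimethylsilyl)vinyllithium | C[Si](C)(C)/C=C/[Li]
F6 | step 5 | lithium pentacarbonyl[(E)‑1‑oxido‑3‑(trimethylsilyl)prop‑2‑en‑1‑ylidene]chromate | [Li+].[O-]C(/C=C/[Si](C)(C)C)=[Cr](=C=O)(=C=O)(=C=O)(=C=O)=C=O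
F7 | step 5 | pentacarbonyl{methoxy[(E)‑2‑(trimethylsilyl)vinyl]carbene}chromium | COC(/C=C/[Si](C)(C)C)=[Cr](=C=O)(=C=O)(=C=O)(=C=O)=C=O
F8 | step 5 | tricarbonyl{η6‑[2‑(2,4‑dibromophenoxy)‑4‑methoxyphenoxy]trimethylsilane}chromium, Cr(CO)3 bound to ring A | COc1ccc(O[Si](C)(C)C)c(Oc2ccc(Br)cc2Br)c1.O=C=[Cr](=C=O)=C=O
F9 | step 5 | [2‑(2,4‑dibromophenoxy)‑4‑methoxyphenoxy]trimethylsilane | COc1ccc(O[Si](C)(C)C)c(Oc2ccc(Br)cc2Br)c1
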